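**Retrosynthetic overview**
1. Target ⇐ hexabenzyl biflavone ⇐ bis(2'-hydroxychalcone): both pyranone rings (rings C) are closed last and together, each by O1–C2 bond formation with dehydrogenation; the benzyl ethers fall in the same flask.
2. Bis-chalcone ⇐ biaryl chalcone-aldehyde + 2-hydroxy-4,6-bis(benzyloxy)acetophenone (Claisen–Schmidt; chain of the apigenin-type unit).
3. Chalcone-aldehyde ⇐ 3'-iodochalcone + aryl pinacol boronate (Suzuki–Miyaura; the 3',8'' biaryl bond is made before any heterocycle); iodochalcone ⇐ iodoacetophenone + O-benzylvanillin.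
4. Ring order: all five benzene rings are bought; the two pyranone rings are the only rings made, both in the last step; the single free phenol next to iodine fixes the 8-aryl regiochemistry.

Assumption: the SMILES holds no stereocentre and no defined axis (the 3',8'' biaryl axis is taken as freely rotating), so the target is one achiral constitution and needs no enantiocontrol; the only stereo-elements on the way are two (E) enones that vanish in the last step.

Step 1
Reactants: 1 2',4',6'-trihydroxyacetophenone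
Product: 2 1-[2,4-bis(benzyloxy)-6-hydroxyphenyl]ethanone
Conditions: BnBr (2.05 equiv), K2CO3 (2.2 equiv), DMF, 0 °C to rt, 16 h
Reagents that add atoms: benzyl bromide, BrCc1ccccc1
Why: Williamson ether synthesis; the 4-OH and one of the two equivalent ortho OH groups are alkylated, after which the last ortho phenol is locked in a hydrogen bond to the ketone and stays free, so 2 keeps exactly the one phenol that later becomes O1 of ring C.

Step 2
Reactants: 2 1-[2,4-bis(benzyloxy)-6-hydroxyphenyl]ethanone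
Product: 3 1-[4,6-bis(benzyloxy)-2-hydroxy-3-iodophenyl]ethanone
Conditions: BnMe3N·ICl2 (1.05 equiv), CaCO3, CH2Cl2–MeOH, rt
Reagents that add atoms: benzyltrimethylammonium dichloroiodate, C[N+](C)(C)Cc1ccccc1.Cl[I-]Cl
Why: Electrophilic aromatic iodination; the free phenol is the strongest activator and directs iodine to its ortho position C3 (as with the known dimethyl ether analogue), which puts the halogen next to the future O1 and so fixes the 8-aryl pattern.

Step 3
Reactants: 3 1-[4,6-bis(benzyloxy)-2-hydroxy-3-iodophenyl]ethanone; 4 4-(benzyloxy)-3-methoxybenzaldehyde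
Product: 5 (E)-1-[4,6-bis(benzyloxy)-2-hydroxy-3-iodophenyl]-3-[4-(benzyloxy)-3-methoxyphenyl]prop-2-en-1-one
Conditions: KOH (50% aq.), EtOH–THF, rt, 36 h
Reagents that add atoms: none
Why: Claisen–Schmidt (crossed aldol) condensation of the methyl ketone enolate with a non-enolisable aldehyde, E1cB dehydration giving the conjugated (E) enone as the thermodynamic isomer; aryl iodide and benzyl ethers are inert to aqueous KOH at rt.

Step 4
Reactants: 6 4-(benzyloxy)-3-bromobenzaldehyde; 5 (E)-1-[4,6-bis(benzyloxy)-2-hydroxy-3-iodophenyl]-3-[4-(benzyloxy)-3-methoxyphenyl]prop-2-en-1-one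
Product: 8 4-(benzyloxy)-3-{4,6-bis(benzyloxy)-3-[(E)-3-(4-(benzyloxy)-3-methoxyphenyl)prop-2-enoyl]-2-hydroxyphenyl}benzaldehyde, via pinacol boronate 7 (not isolated)
Conditions: 6, B2pin2 (1.1 equiv), PdCl2(dppf) (3 mol %), KOAc, 1,4-dioxane, 90 °C; then 5 (0.85 equiv), Pd(OAc)2 (3 mol %), SPhos (6 mol %), K3PO4 (aq.), 80 °C, one pot
Reagents that add atoms: bis(pinacolato)diboron, CC1(C)OB(OC1(C)C)B1OC(C)(C)C(C)(C)O1 (its boron sits in 7 only and is lost on coupling)
Why: Miyaura borylation of the aryl bromide, then Suzuki–Miyaura cross-coupling with the aryl iodide in the same flask, the bulky electron-rich SPhos ligand serving the tri-ortho-substituted biaryl; aldehyde, enone, free phenol and benzyl ethers tolerate both stages and no stereocentre is formed.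

Step 5
Reactants: 8 4-(benzyloxy)-3-{4,6-bis(benzyloxy)-3-[(E)-3-(4-(benzyloxy)-3-methoxyphenyl)prop-2-enoyl]-2-hydroxyphenyl}benzaldehyde; 2 1-[2,4-bis(benzyloxy)-6-hydroxyphenyl]ethanone
Product: 9 (E)-1-[2,4-bis(benzyloxy)-6-hydroxyphenyl]-3-[4-(benzyloxy)-3-{4,6-bis(benzyloxy)-3-[(E)-3-(4-(benzyloxy)-3-methoxyphenyl)prop-2-enoyl]-2-hydroxyphenyl}phenyl]prop-2-en-1-one
Conditions: 2 (1.2 equiv), KOH (50% aq.), EtOH–THF, rt, 48 h
Reagents that add atoms: none
Why: Second Claisen–Schmidt condensation; 8 has no enolisable methyl ketone left, so only the enolate of 2 adds to its aldehyde, and E1cB dehydration gives the second (E) enone.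

Step 6
Reactants: 9 (E)-1-[2,4-bis(benzyloxy)-6-hydroxyphenyl]-3-[4-(benzyloxy)-3-{4,6-bis(benzyloxy)-3-[(E)-3-(4-(benzyloxy)-3-methoxyphenyl)prop-2-enoyl]-2-hydroxyphenyl}phenyl]prop-2-en-1-one
Product: 11 8-[5-(5,7-dihydroxy-4-oxo-4H-chromen-2-yl)-2-hydroxyphenyl]-5,7-dihydroxy-2-(4-hydroxy-3-methoxyphenyl)-4H-chromen-4-one, via hexabenzyl biflavone 10 (not isolated)
Conditions: Pd/C (10 wt % Pd, 20 mol % Pd), KOAc (2 equiv), AcOH (5 equiv), DMA, O2 (1 atm), 100 °C; then N2 purge, THF–MeOH added, H2 (1 atm), 40 °C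
Reagents that add atoms: none
Why: Proposed new method: one charge of Pd/C is used under two atmospheres; under O2 the acetate buffer equilibrates each 2'-hydroxychalcone with its flavanone by 6-endo oxa-Michael addition (this makes both O1–C2 bonds and both rings C, each from the only free phenol, so unit 2 can only become the 8-aryl isomer), oxidised surface sites (divalent palladium carboxylate) palladate the flavanone enol at C3, and syn β-hydride elimination of the benzylic C2–H releases the aromatic 4-pyranone while O2 returns the palladium hydride to the oxidised site and water, with no benzyl ether cleaved because no hydride reservoir exists under O2; after the purge the same metal, now zerovalent palladium under H2, hydrogenolyses the six aryl benzyl ethers to toluene and leaves the aromatic pyranone C2=C3 bond and the aryl methyl ether alone; the closest known reaction types are the homogeneous aerobic α,β-dehydrogenation of chromanones and the oxidative cyclisation of 2'-hydroxy(dihydro)chalcones by divalent palladium salts with O2, and the one-pot reuse of palladium from a first catalytic reaction for a later hydrogenation; no stereocentre is formed.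

**Compound list**
1 | 2',4',6'-trihydroxyacetophenone (phloroacetophenone) | CC(=O)c1c(O)cc(O)cc1O | starting material
2 | 1-[2,4-bis(benzyloxy)-6-hydroxyphenyl]ethanone | CC(=O)c1c(O)cc(OCc2ccccc2)cc1OCc1ccccc1 | intermediate
3 | 1-[4,6-bis(benzyloxy)-2-hydroxy-3-iodophenyl]ethanone | CC(=O)c1c(O)c(I)c(OCc2ccccc2)cc1OCc1ccccc1 | intermediate
4 | 4-(benzyloxy)-3-methoxybenzaldehyde (O-benzylvanillin) | COc1cc(C=O)ccc1OCc1ccccc1 | starting material
5 | (E)-1-[4,6-bis(benzyloxy)-2-hydroxy-3-iodophenyl]-3-[4-(benzyloxy)-3-methoxyphenyl]prop-2-en-1-one | COc1cc(/C=C/C(=O)c2c(O)c(I)c(OCc3ccccc3)cc2OCc2ccccc2)ccc1OCc1ccccc1 | intermediate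
6 | 4-(benzyloxy)-3-bromobenzaldehyde | O=Cc1ccc(OCc2ccccc2)c(Br)c1 | starting material
7 | 4-(benzyloxy)-3-(4,4,5,5-tetramethyl-1,3,2-dioxaborolan-2-yl)benzaldehyde | O=Cc1ccc(OCc2ccccc2)c(B2OC(C)(C)C(C)(C)O2)c1 | intermediate
8 | 4-(benzyloxy)-3-{4,6-bis(benzyloxy)-3-[(E)-3-(4-(benzyloxy)-3-methoxyphenyl)prop-2-enoyl]-2-hydroxyphenyl}benzaldehyde | COc1cc(/C=C/C(=O)c2c(O)c(-c3cc(C=O)ccc3OCc3ccccc3)c(OCc3ccccc3)cc2OCc2ccccc2)ccc1OCc1ccccc1 | intermediate
9 | (E)-1-[2,4-bis(benzyloxy)-6-hydroxyphenyl]-3-[4-(benzyloxy)-3-{4,6-bis(benzyloxy)-3-[(E)-3-(4-(benzyloxy)-3-methoxyphenyl)prop-2-enoyl]-2-hydroxyphenyl}phenyl]prop-2-en-1-one | COc1cc(/C=C/C(=O)c2c(O)c(-c3cc(/C=C/C(=O)c4c(O)cc(OCc5ccccc5)cc4OCc4ccccc4)ccc3OCc3ccccc3)c(OCc3ccccc3)cc2OCc2ccccc2)ccc1OCc1ccccc1 | intermediate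
10 | 5,7-bis(benzyloxy)-8-{2-(benzyloxy)-5-[5,7-bis(benzyloxy)-4-oxo-4H-chromen-2-yl]phenyl}-2-[4-(benzyloxy)-3-methoxyphenyl]-4H-chromen-4-one | COc1cc(-c2cc(=O)c3c(OCc4ccccc4)cc(OCc4ccccc4)c(-c4cc(-c5cc(=O)c6c(OCc7ccccc7)cc(OCc7ccccc7)cc6o5)ccc4OCc4ccccc4)c3o2)ccc1OCc1ccccc1 | intermediate
11 | 8-[5-(5,7-dihydroxy-4-oxo-4H-chromen-2-yl)-2-hydroxyphenyl]-5,7-dihydroxy-2-(4-hydroxy-3-methoxyphenyl)-4H-chromen-4-one (CNP0179340.0) | COc1cc(-c2cc(=O)c3c(O)cc(O)c(-c4cc(-c5cc(=O)c6c(O)cc(O)cc6o5)ccc4O)c3o2)ccc1O | target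

**Step count**
Total steps: 6. Longest linear sequence: 6 steps (1 → 2 → 3 → 5 → 8 → 9 → 11); 4 and 6 enter as purchased side inputs.

**Steps most likely to fail**

Step 6 (the proposed new step). Pd/C may not turn over under O2 for both enolate dehydrogenations, and any flavanone left over would stay as flavanone or be over-reduced in the H2 stage. The fallback uses known chemistry and sets out from 9. I2 (10–20 mol % per enone) in DMSO at 130 °C closes and dehydrogenates both halves, the standard iodine-catalysed oxidative cyclisation of 2'-hydroxychalcones with DMSO as terminal oxidant, and gives 10, which is now isolated. H2 (1 atm), Pd/C, THF–MeOH, rt then removes the six benzyl groups and the route is back at 11. No compound outside the list is made (F0).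

Step 4. The aryl iodide is flanked by a free phenol and a benzyloxy group, so the tri-ortho-substituted coupling competes with protodeiodination. The aqueous base can also partly close the chalcone to its flavanone; that isomer reopens in step 5 and converges in step 6, but it complicates isolation. The fallback sets out from 5 and makes the pyranone ring of unit 2 before the biaryl bond. I2 in DMSO at 130 °C turns 5 into 5,7-bis(benzyloxy)-2-[4-(benzyloxy)-3-methoxyphenyl]-8-iodo-4H-chromen-4-one F1, which has no free phenol and no chalcone–flavanone equilibrium. Suzuki–Miyaura coupling of F1 with boronate 7 (made from 6 as in step 4) gives 4-(benzyloxy)-3-{5,7-bis(benzyloxy)-2-[4-(benzyloxy)-3-methoxyphenyl]-4-oxo-4H-chromen-8-yl}benzaldehyde F2. Claisen–Schmidt condensation of F2 with 2 gives 5,7-bis(benzyloxy)-8-{2-(benzyloxy)-5-[(E)-3-(2,4-bis(benzyloxy)-6-hydroxyphenyl)-3-oxoprop-1-enyl]phenyl}-2-[4-(benzyloxy)-3-methoxyphenyl]-4H-chromen-4-one F3. Its single remaining chalcone is closed under the conditions of step 6 (or with I2/DMSO), which brings the route back at 10 and on to 11.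

Step 5. The aldehyde 8 is large and poorly soluble, the enolate of 2 can add in Michael fashion to the enone already present, and long exposure to KOH invites retro-aldol scrambling. The fallback changes the order of fragment assembly and sets out from 2 and 6. Claisen–Schmidt condensation of these two small partners gives (E)-1-[2,4-bis(benzyloxy)-6-hydroxyphenyl]-3-[4-(benzyloxy)-3-bromophenyl]prop-2-en-1-one F4. Miyaura borylation (B2pin2, PdCl2(dppf), KOAc, 1,4-dioxane, 85 °C) gives (E)-1-[2,4-bis(benzyloxy)-6-hydroxyphenyl]-3-[4-(benzyloxy)-3-(4,4,5,5-tetramethyl-1,3,2-dioxaborolan-2-yl)phenyl]prop-2-en-1-one F5. Suzuki–Miyaura coupling of F5 with iodochalcone 5 (Pd(OAc)2, SPhos, K3PO4) joins the two chalcones and comes back to the route at 9.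

**Further compounds**
F1 | step 4 | 5,7-bis(benzyloxy)-2-[4-(benzyloxy)-3-methoxyphenyl]-8-iodo-4H-chromen-4-one | COc1cc(-c2cc(=O)c3c(OCc4ccccc4)cc(OCc4ccccc4)c(I)c3o2)ccc1OCc1ccccc1
F2 | step 4 | 4-(benzyloxy)-3-{5,7-bis(benzyloxy)-2-[4-(benzyloxy)-3-methoxyphenyl]-4-oxo-4H-chromen-8-yl}benzaldehyde | COc1cc(-c2cc(=O)c3c(OCc4ccccc4)cc(OCc4ccccc4)c(-c4cc(C=O)ccc4OCc4ccccc4)c3o2)ccc1OCc1ccccc1
F3 | step 4 | 5,7-bis(benzyloxy)-8-{2-(benzyloxy)-5-[(E)-3-(2,4-bis(benzyloxy)-6-hydroxyphenyl)-3-oxoprop-1-enyl]phenyl}-2-[4-(benzyloxy)-3-methoxyphenyl]-4H-chromen-4-one | COc1cc(-c2cc(=O)c3c(OCc4ccccc4)cc(OCc4ccccc4)c(-c4cc(/C=C/C(=O)c5c(O)cc(OCc6ccccc6)cc5OCc5ccccc5)ccc4OCc4ccccc4)c3o2)ccc1OCc1ccccc1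
F4 | step 5 | (E)-1-[2,4-bis(benzyloxy)-6-hydroxyphenyl]-3-[4-(benzyloxy)-3-bromophenyl]prop-2-en-1-one | O=C(/C=C/c1ccc(OCc2ccccc2)c(Br)c1)c1c(O)cc(OCc2ccccc2)cc1OCc1ccccc1
F5 | step 5 | (E)-1-[2,4-bis(benzyloxy)-6-hydroxyphenyl]-3-[4-(benzyloxy)-3-(4,4,5,5-tetramethyl-1,3,2-dioxaborolan-2-yl)phenyl]prop-2-en-1-one | O=C(/C=C/c1ccc(OCc2ccccc2)c(B2OC(C)(C)C(C)(C)O2)c1)c1c(O)cc(OCc2ccccc2)cc1OCc1ccccc1
F0 | step 6 | none | none
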